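**Plan**
Cuts: in the upper unit O1–C8a and C8–O together, then C2–aryl (ring B), C3–O and the interflavan bond C4–C6'. In the lower unit O1'–C8a', C2'–aryl and C3'–C4'.
Enabling feature: ring A of the upper unit carries three contiguous oxygens (O1 on C8a, OH on C8, OH on C7). An aryne across C8–C8a can therefore take the tethered C2 alkoxide at C8a and an oxygen electrophile at C8 in one operation, and the C7 ether steers the addition.
Forward order: the chain C4'–C3'–C2' is built by glycolate aldol and aryl Grignard addition, ring C' by Pd-catalysed aryl ether closure, then C6' is brominated and borylated. Conjugate addition to 7-(benzyloxy)-8-iodocoumarin joins the halves. The lactone is hydroxylated, reduced and arylated at C2, its ring oxygen becomes the sulfonate leaving group, and ring C closes last.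
Stereochemistry: C3'/C4' come from the (R)-4-benzyloxazolidinone syn aldol, C4 from the chiral rhodium catalyst, C3 from attack on the lactone enolate anti to the C4 aryl group, and C2' and C2 from chelation-controlled aryl addition to α-benzyloxy aldehydes (syn).
Both pyran rings close at the aryl–oxygen bond, so the carbinol centres are retained and syn becomes 2,3-cis. Chelated hydride reduction of a C2 aryl ketone would give the anti alcohol and hence the 2,3-trans flavan, so the aryl group, not hydride, is the incoming nucleophile.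

Key step: step 22

Remark: flavan numbering is kept for open-chain precursors and primes mark the lower unit. α/β mean below/above the flavan drawn with ring A on the left and O1 on top. ArL is the (2R,3S,4S)-3,7,8-tris(benzyloxy)-2-[3,4-bis(benzyloxy)phenyl]-4-[(tert-butyldimethylsilyl)oxy]chroman-6-yl group. The sense of induction known for simple coumarins is assumed to hold in step 16; the antipodal ligand would correct a reversal.

Step 1
Reactants: 1 3,4-dihydroxybenzaldehyde
Product: 2 4-(benzyloxy)-3-hydroxybenzaldehyde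
Conditions: BnBr (1.0 equiv), NaHCO3, DMF, 40 °C
Reagents that add atoms: benzyl bromide BrCc1ccccc1
Why: The 4-OH, para to the formyl group, is the more acidic phenol, so a weak base and one equivalent of halide should give a selective Williamson etherification at O4.

Step 2
Reactants: 2 4-(benzyloxy)-3-hydroxybenzaldehyde
Product: 3 4-(benzyloxy)-2-bromo-3-hydroxybenzaldehyde
Conditions: Br2, NaOAc, Fe powder (cat.), AcOH, rt
Reagents that add atoms: bromine BrBr
Why: Electrophilic aromatic bromination is steered by the free 3-OH to its ortho position C2, as is established for the 4-O-methyl analogue under the same buffered conditions.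

Step 3
Reactants: 3 4-(benzyloxy)-2-bromo-3-hydroxybenzaldehyde
Product: 4 3,4-bis(benzyloxy)-2-bromobenzaldehyde
Conditions: BnBr, K2CO3, DMF, rt
Reagents that add atoms: benzyl bromide BrCc1ccccc1
Why: Williamson etherification of the remaining phenol completes ring A' with bromine on the future C8a'.

Step 4
Reactants: 5 (R)-4-benzyloxazolidin-2-one; 6 (benzyloxy)acetyl chloride
Product: 7 (R)-4-benzyl-3-[(benzyloxy)acetyl]oxazolidin-2-one
Conditions: Et3N, DMAP (cat.), CH2Cl2, 0 °C to rt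
Reagents that add atoms: none
Why: DMAP-catalysed N-acylation of an oxazolidinone by an acid chloride is a routine way to the glycolyl imide.

Step 5
Reactants: 7 (R)-4-benzyl-3-[(benzyloxy)acetyl]oxazolidin-2-one; 4 3,4-bis(benzyloxy)-2-bromobenzaldehyde
Product: 9 (R)-4-benzyl-3-{(2R,3S)-2-(benzyloxy)-3-[3,4-bis(benzyloxy)-2-bromophenyl]-3-hydroxypropanoyl}oxazolidin-2-one, via Z-dibutylboron enolate 8 (not isolated)
Conditions: Bu2BOTf, Et3N, CH2Cl2, −78 to 0 °C; 4, −78 to 0 °C; H2O2, pH 7 buffer, MeOH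
Reagents that add atoms: none
Why: In the Evans syn-aldol reaction the Z-boron enolate reacts through a closed chair transition state on the face away from the benzyl group of the (R)-auxiliary, which sets C3' and C4' together as the syn pair that later reads 3,4-trans.

Step 6
Reactants: 9 syn-aldol adduct
Product: 10 (R)-4-benzyl-3-{(2R,3S)-2-(benzyloxy)-3-[3,4-bis(benzyloxy)-2-bromophenyl]-3-[(tert-butyldimethylsilyl)oxy]propanoyl}oxazolidin-2-one
Conditions: TBSOTf, 2,6-lutidine, CH2Cl2, 0 °C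
Reagents that add atoms: tert-butyldimethylsilyl triflate CC(C)(C)[Si](C)(C)OS(=O)(=O)C(F)(F)F
Why: Silylation under non-basic conditions avoids retro-aldol cleavage, and the bulky non-chelating silyl ether leaves only the α-benzyloxy group available for chelation in step 10.

Step 7
Reactants: 10 silylated imide
Product: 11 (2S,3S)-2-(benzyloxy)-3-[3,4-bis(benzyloxy)-2-bromophenyl]-3-[(tert-butyldimethylsilyl)oxy]propan-1-ol
Conditions: LiBH4, H2O (1 equiv), Et2O, 0 °C
Reagents that add atoms: none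
Why: Hydride attacks the more electrophilic exocyclic imide carbonyl, so reductive removal of the auxiliary gives the primary alcohol without touching the two stereocentres or the aryl bromide.

Step 8
Reactants: 11 primary alcohol
Product: 12 (2R,3S)-2-(benzyloxy)-3-[3,4-bis(benzyloxy)-2-bromophenyl]-3-[(tert-butyldimethylsilyl)oxy]propanal
Conditions: Dess–Martin periodinane, CH2Cl2, 0 °C to rt
Reagents that add atoms: none
Why: The Dess–Martin oxidation is base-free, so the α-alkoxy aldehyde should form without epimerisation at C3'.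

Step 9
Reactants: 13 4-bromobenzene-1,2-diol
Product: 14 1,2-bis(benzyloxy)-4-bromobenzene
Conditions: BnBr (2.2 equiv), K2CO3, DMF, rt
Reagents that add atoms: benzyl bromide BrCc1ccccc1
Why: Double Williamson etherification gives the ring B' building block.

Step 10
Reactants: 12 α-benzyloxy aldehyde; 14 1,2-bis(benzyloxy)-4-bromobenzene
Product: 16 (1R,2S,3S)-2-(benzyloxy)-3-[3,4-bis(benzyloxy)-2-bromophenyl]-1-[3,4-bis(benzyloxy)phenyl]-3-[(tert-butyldimethylsilyl)oxy]propan-1-ol (all-syn), via 3,4-bis(benzyloxy)phenylmagnesium bromide 15 (not isolated)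
Conditions: 14, Mg, THF, reflux; then 12, MgBr2·OEt2, CH2Cl2, −78 °C; H2O
Reagents that add atoms: none
Why: In this chelation-controlled Grignard addition (Cram chelate model) magnesium bridges the aldehyde oxygen and the C3' benzyloxy oxygen and the aryl group enters from the side of the C3' hydrogen, which sets C2' with its OH syn to the C3' ether.

Step 11
Reactants: 16 bromo alcohol
Product: 17 (2R,3S,4S)-3,7,8-tris(benzyloxy)-2-[3,4-bis(benzyloxy)phenyl]-4-[(tert-butyldimethylsilyl)oxy]chroman (2α-aryl 3α-OBn 4β-OTBS)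
Conditions: Pd(OAc)2 (5 mol %), 2-(di-tert-butylphosphino)-1,1'-binaphthyl, Cs2CO3, toluene, 80 °C
Reagents that add atoms: none
Why: Palladium-catalysed intramolecular aryl etherification (Buchwald–Hartwig-type C–O coupling) closes ring C' at O1'–C8a' without touching the C2'–O bond, so the syn alcohol is carried over as the 2,3-cis flavan.

Step 12
Reactants: 17 protected lower flavan
Product: 18 (2R,3S,4S)-6-bromo-3,7,8-tris(benzyloxy)-2-[3,4-bis(benzyloxy)phenyl]-4-[(tert-butyldimethylsilyl)oxy]chroman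
Conditions: NBS (1.0 equiv), CH2Cl2, −78 to −20 °C
Reagents that add atoms: N-bromosuccinimide O=C1CCC(=O)N1Br
Why: Electrophilic aromatic bromination should go to C6', which is para to O1' and ortho to the C7' ether (resorcinol-type double activation), whereas C5' and the free positions of ring B' each feel only one conjugating oxygen.

Step 13
Reactants: 18 C6' bromide
Product: 20 ArL-boronic acid [(2R,3S,4S)-3,7,8-tris(benzyloxy)-2-[3,4-bis(benzyloxy)phenyl]-4-[(tert-butyldimethylsilyl)oxy]chroman-6-yl]boronic acid, via C6'-aryllithium 19 (not isolated)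
Conditions: nBuLi, THF, −78 °C; B(OiPr)3, −78 °C to rt; H2O
Reagents that add atoms: triisopropyl borate CC(C)OB(OC(C)C)OC(C)C; water O
Why: Bromine–lithium exchange at −78 °C outruns deprotonation of the benzyl ethers, and trapping of the aryllithium with a borate ester followed by hydrolysis is the standard route to an arylboronic acid.

Step 14
Reactants: 21 7-hydroxycoumarin (umbelliferone)
Product: 22 7-hydroxy-8-iodocoumarin
Conditions: I2, KI, aq. NH3, rt
Reagents that add atoms: iodine II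
Why: Iodination of the phenoxide of a 7-hydroxycoumarin takes place at C8, the more nucleophilic ortho position, as in the formylation, aminomethylation and Claisen chemistry of this ring system.

Step 15
Reactants: 22 7-hydroxy-8-iodocoumarin
Product: 23 7-(benzyloxy)-8-iodocoumarin
Conditions: BnBr, K2CO3, acetone, reflux
Reagents that add atoms: benzyl bromide BrCc1ccccc1
Why: Williamson etherification caps O7 and gives an acceptor that already holds C2, C3, C4, ring A, the C8 iodide and the C8a oxygen that will later leave.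

Step 16
Reactants: 20 ArL-boronic acid; 23 7-(benzyloxy)-8-iodocoumarin
Product: 24 (4S)-7-(benzyloxy)-8-iodo-4-ArL-chroman-2-one (ArL on the β face)
Conditions: Rh(acac)(C2H4)2 (5 mol %), (S)-SEGPHOS, dioxane/H2O 10:1, 60 °C
Reagents that add atoms: none
Why: In this rhodium-catalysed asymmetric 1,4-addition of an arylboronic acid to a coumarin (Hayashi–Miyaura reaction) the aryl–rhodium species inserts the C3=C4 bond and water protonates the enolate, and the (S)-ligand is chosen because its antipode is known to deliver aryl groups to the α face of coumarins, so ArL should enter on the β face and set C4.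

Step 17
Reactants: 24 4-aryl dihydrocoumarin
Product: 26 (3R,4S)-7-(benzyloxy)-3-hydroxy-8-iodo-4-ArL-chroman-2-one (3α-OH 4β-ArL), via potassium lactone enolate 25 (not isolated)
Conditions: KN(SiMe3)2, THF, −78 °C; 2-(phenylsulfonyl)-3-phenyloxaziridine, −78 °C; AcOH
Reagents that add atoms: 2-(phenylsulfonyl)-3-phenyloxaziridine O=S(=O)(c1ccccc1)N1OC1c1ccccc1
Why: In this enolate oxidation with an N-sulfonyloxaziridine (Davis oxidation) the oxidant approaches the flat lactone enolate anti to the pseudo-axial C4 aryl group, which sets C3 trans to C4, and the low temperature suppresses loss of phenoxide to a ketene.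

Step 18
Reactants: 26 α-hydroxy lactone
Product: 27 (3R,4S)-3,7-bis(benzyloxy)-8-iodo-4-ArL-chroman-2-one
Conditions: BnBr, Ag2O, CH2Cl2, rt, dark
Reagents that add atoms: benzyl bromide BrCc1ccccc1
Why: Silver-oxide-mediated benzylation works under essentially neutral conditions, so the aryl lactone is not opened and C3 is not epimerised, and the chelating benzyl ether blocks O3 from any later ring closure.

Step 19
Reactants: 27 3-benzyloxy lactone
Product: 28 (3R,4S)-3,7-bis(benzyloxy)-8-iodo-4-ArL-chroman-2-ol (lactol; both C2 anomers)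
Conditions: iBu2AlH (1.1 equiv), toluene, −78 °C
Reagents that add atoms: none
Why: In this partial lactone reduction the tetrahedral aluminium hemiacetal is stable at −78 °C and gives the 2-chromanol on hydrolysis, the aryl iodide and all ethers being inert to iBu2AlH.

Step 20
Reactants: 28 lactol; 29 1-(benzyloxy)-4-bromobenzene
Product: 32 (1R,2R)-2-(benzyloxy)-3-[4-(benzyloxy)-2-hydroxy-3-iodophenyl]-1-[4-(benzyloxy)phenyl]-3-ArL-propan-1-ol (flavan C2–OH and C3–OBn syn; flavan C4 as in 24), via 4-(benzyloxy)phenylmagnesium bromide 30 (not isolated), via open-chain phenoxide aldehyde 31 (not isolated)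
Conditions: 29, Mg, THF; then 28, THF/CH2Cl2, −40 to 0 °C; H2O
Reagents that add atoms: none
Why: In this Grignard addition to a lactol the first equivalent opens the hemiacetal to the magnesium phenoxide aldehyde and the second adds under Cram chelate control (magnesium between C2=O and the C3 benzyloxy oxygen, attack from the side of H3), which sets C2 syn to C3, while the electron-rich iodophenoxide ring resists iodine–magnesium exchange with an aryl Grignard reagent.

Step 21
Reactants: 32 phenol alcohol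
Product: 33 3-(benzyloxy)-2-iodo-6-[(2R,3R)-2-(benzyloxy)-3-[4-(benzyloxy)phenyl]-3-hydroxy-1-ArL-propyl]phenyl 4-chlorobenzenesulfonate (C2 alcohol free; all centres as in 32)
Conditions: 4-ClC6H4SO2Cl, Et3N, CH2Cl2, 0 °C
Reagents that add atoms: 4-chlorobenzenesulfonyl chloride O=S(=O)(Cl)c1ccc(Cl)cc1
Why: The phenol is by far the more acidic hydroxyl and is sulfonylated selectively under amine base at 0 °C, leaving the secondary benzylic alcohol free.

Step 22
Reactants: 33 iodoaryl sulfonate alcohol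
Product: 38 (2R,3R)-3,7-bis(benzyloxy)-2-[4-(benzyloxy)phenyl]-4β-ArL-chroman-8-ol (2,3-cis-3,4-trans), via C8-magnesiated alkoxide 34 (not isolated), via C8–C8a aryne alkoxide 35 (not isolated), via cyclised C8 arylmagnesium chloride 36 (not isolated), via C8 dimethyl boronate 37 (not isolated)
Conditions: iPrMgCl (2.0 equiv), THF, −78 °C, then to rt; B(OMe)3, −78 °C to rt; H2O2, aq. NaOH, 0 °C
Reagents that add atoms: hydrogen peroxide OO
Why: Proposed new method: the first equivalent of iPrMgCl turns the C2 alcohol into its magnesium alkoxide and the second exchanges the C8 iodide, and on warming the 2-magnesiated aryl sulfonate 34 expels chloromagnesium 4-chlorobenzenesulfonate to give the C8–C8a aryne 35. The tethered alkoxide adds to C8a in a 6-exo-dig closure that forms ring C (O1, C2, C3, C4, C4a, C8a) and leaves the carbanion on C8 as arylmagnesium 36, which B(OMe)3 converts into boronate 37 and alkaline H2O2 into the C8 phenol by aryl migration from boron to oxygen. The closest known reactions are aryne generation from 2-iodoaryl 4-chlorobenzenesulfonates with iPrMgCl (where magnesium thiolates and amides add and the adduct arylmagnesium is trapped by electrophiles), base-mediated alkoxide–aryne closures of chromans, and borylation–oxidation of aryl Grignard reagents, but a tethered oxygen nucleophile and an oxidative trap have not been combined in one sequence. No stereocentre is created, because the C2–O bond is never broken and the syn C2/C3 array of 33 therefore reappears as the 2,3-cis flavan. The regioselectivity needed at the aryne is secured twice, since the inductively withdrawing C7 benzyloxy group next to C8 makes the distal carbon C8a the electrophilic one and the three-carbon tether can reach only C8a. Chemoselectivity rests on the benzyl cap on O3, which excludes the competing five-membered closure, and on using no more than two equivalents of iPrMgCl, so that no external carbon nucleophile is left when the aryne appears.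

Step 23
Reactants: 38 protected dimer with free C8 hydroxyl
Product: 39 (2R,3R)-3,7-bis(benzyloxy)-2-[4-(benzyloxy)phenyl]-4β-[(2R,3R,4S)-3,7,8-tris(benzyloxy)-2-[3,4-bis(benzyloxy)phenyl]-4-hydroxychroman-6-yl]chroman-8-ol
Conditions: Bu4NF, AcOH, THF, rt
Reagents that add atoms: none
Why: Fluoride attacks silicon only, so the C4'–O bond and its configuration stay untouched, and the acetic acid buffer keeps the liberated alkoxide and the C8 phenoxide from causing side reactions.

Step 24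
Reactants: 39 octabenzyl ether
Product: 40 (2R,3R,4S)-2-(4-hydroxyphenyl)-4-[(2R,3R,4S)-2-(3,4-dihydroxyphenyl)-3,4,7,8-tetrahydroxychroman-6-yl]chroman-3,7,8-triol (CNP0275688.1)
Conditions: H2 (1 atm), Pd(OH)2/C, THF/MeOH/H2O, rt
Reagents that add atoms: none
Why: Catalytic hydrogenolysis cleaves the eight O–CH2Ph bonds, while in a neutral medium the hindered secondary C4'–OH, the C2–O1 bonds and the interflavan C4–C6' bond should persist, as in the final deprotection of benzylated proanthocyanidins.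

**Compound list**
1 | 3,4-dihydroxybenzaldehyde | O=Cc1ccc(O)c(O)c1 | starting material
2 | 4-(benzyloxy)-3-hydroxybenzaldehyde | O=Cc1ccc(OCc2ccccc2)c(O)c1 | intermediate
3 | 4-(benzyloxy)-2-bromo-3-hydroxybenzaldehyde | O=Cc1ccc(OCc2ccccc2)c(O)c1Br | intermediate
4 | 3,4-bis(benzyloxy)-2-bromobenzaldehyde | O=Cc1ccc(OCc2ccccc2)c(OCc2ccccc2)c1Br | intermediate
5 | (R)-4-benzyloxazolidin-2-one | O=C1N[C@H](Cc2ccccc2)CO1 | starting material
6 | (benzyloxy)acetyl chloride | O=C(Cl)COCc1ccccc1 | starting material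
7 | (R)-4-benzyl-3-[(benzyloxy)acetyl]oxazolidin-2-one | O=C(COCc1ccccc1)N1C(=O)OC[C@H]1Cc1ccccc1 | intermediate
8 | Z-dibutylboron enolate of 7 | c1ccccc1CO/C=C(/N1C(=O)OC[C@H]1Cc1ccccc1)OB(CCCC)CCCC | intermediate
9 | (R)-4-benzyl-3-{(2R,3S)-2-(benzyloxy)-3-[3,4-bis(benzyloxy)-2-bromophenyl]-3-hydroxypropanoyl}oxazolidin-2-one | Brc1c(OCc5ccccc5)c(OCc5ccccc5)ccc1[C@H](O)[C@@H](OCc5ccccc5)C(=O)N2C(=O)OC[C@H]2Cc3ccccc3 | intermediate
10 | tert-butyldimethylsilyl ether of 9 (2R,3S) | Brc1c(OCc5ccccc5)c(OCc5ccccc5)ccc1[C@H](O[Si](C)(C)C(C)(C)C)[C@@H](OCc5ccccc5)C(=O)N2C(=O)OC[C@H]2Cc3ccccc3 | intermediate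
11 | (2S,3S)-2-(benzyloxy)-3-[3,4-bis(benzyloxy)-2-bromophenyl]-3-[(tert-butyldimethylsilyl)oxy]propan-1-ol | Brc1c(OCc5ccccc5)c(OCc5ccccc5)ccc1[C@H](O[Si](C)(C)C(C)(C)C)[C@@H](OCc5ccccc5)CO | intermediate
12 | (2R,3S)-2-(benzyloxy)-3-[3,4-bis(benzyloxy)-2-bromophenyl]-3-[(tert-butyldimethylsilyl)oxy]propanal | Brc1c(OCc5ccccc5)c(OCc5ccccc5)ccc1[C@H](O[Si](C)(C)C(C)(C)C)[C@@H](OCc5ccccc5)C=O | intermediate
13 | 4-bromobenzene-1,2-diol | Oc1ccc(Br)cc1O | starting material
14 | 1,2-bis(benzyloxy)-4-bromobenzene | Brc1ccc(OCc2ccccc2)c(OCc2ccccc2)c1 | intermediate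
15 | 3,4-bis(benzyloxy)phenylmagnesium bromide | Br[Mg]c1ccc(OCc2ccccc2)c(OCc2ccccc2)c1 | intermediate
16 | (1R,2S,3S)-2-(benzyloxy)-3-[3,4-bis(benzyloxy)-2-bromophenyl]-1-[3,4-bis(benzyloxy)phenyl]-3-[(tert-butyldimethylsilyl)oxy]propan-1-ol | Brc1c(OCc5ccccc5)c(OCc5ccccc5)ccc1[C@H](O[Si](C)(C)C(C)(C)C)[C@@H](OCc5ccccc5)[C@H](O)c3ccc(OCc5ccccc5)c(OCc5ccccc5)c3 | intermediate
17 | (2R,3S,4S)-3,7,8-tris(benzyloxy)-2-[3,4-bis(benzyloxy)phenyl]-4-[(tert-butyldimethylsilyl)oxy]chroman | c1cc2c(c(OCc5ccccc5)c1OCc5ccccc5)O[C@H](c3ccc(OCc5ccccc5)c(OCc5ccccc5)c3)[C@H](OCc5ccccc5)[C@H]2O[Si](C)(C)C(C)(C)C | intermediate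
18 | 6-bromo derivative of 17 | Brc1cc2c(c(OCc5ccccc5)c1OCc5ccccc5)O[C@H](c3ccc(OCc5ccccc5)c(OCc5ccccc5)c3)[C@H](OCc5ccccc5)[C@H]2O[Si](C)(C)C(C)(C)C | intermediate
19 | 6-lithio derivative of 17 | [Li]c1cc2c(c(OCc5ccccc5)c1OCc5ccccc5)O[C@H](c3ccc(OCc5ccccc5)c(OCc5ccccc5)c3)[C@H](OCc5ccccc5)[C@H]2O[Si](C)(C)C(C)(C)C | intermediate
20 | ArL-boronic acid (6-boronic acid of 17) | OB(O)c1cc2c(c(OCc5ccccc5)c1OCc5ccccc5)O[C@H](c3ccc(OCc5ccccc5)c(OCc5ccccc5)c3)[C@H](OCc5ccccc5)[C@H]2O[Si](C)(C)C(C)(C)C | intermediate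
21 | 7-hydroxycoumarin | O=c1ccc2ccc(O)cc2o1 | starting material
22 | 7-hydroxy-8-iodocoumarin | O=c1ccc2ccc(O)c(I)c2o1 | intermediate
23 | 7-(benzyloxy)-8-iodocoumarin | O=c1ccc2ccc(OCc3ccccc3)c(I)c2o1 | intermediate
24 | (4S)-7-(benzyloxy)-8-iodo-4-ArL-chroman-2-one | O=C1Oc3c(ccc(OCc5ccccc5)c3I)[C@H](c3cc4c(c(OCc5ccccc5)c3OCc5ccccc5)O[C@H](c3ccc(OCc5ccccc5)c(OCc5ccccc5)c3)[C@H](OCc5ccccc5)[C@H]4O[Si](C)(C)C(C)(C)C)C1 | intermediate
25 | potassium enolate of 24 | [K+].[O-]C1Oc3c(ccc(OCc5ccccc5)c3I)[C@H](c3cc4c(c(OCc5ccccc5)c3OCc5ccccc5)O[C@H](c3ccc(OCc5ccccc5)c(OCc5ccccc5)c3)[C@H](OCc5ccccc5)[C@H]4O[Si](C)(C)C(C)(C)C)C=1 | intermediate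
26 | (3R,4S)-7-(benzyloxy)-3-hydroxy-8-iodo-4-ArL-chroman-2-one | O=C1Oc3c(ccc(OCc5ccccc5)c3I)[C@H](c3cc4c(c(OCc5ccccc5)c3OCc5ccccc5)O[C@H](c3ccc(OCc5ccccc5)c(OCc5ccccc5)c3)[C@H](OCc5ccccc5)[C@H]4O[Si](C)(C)C(C)(C)C)[C@H]1O | intermediate
27 | (3R,4S)-3,7-bis(benzyloxy)-8-iodo-4-ArL-chroman-2-one | O=C1Oc3c(ccc(OCc5ccccc5)c3I)[C@H](c3cc4c(c(OCc5ccccc5)c3OCc5ccccc5)O[C@H](c3ccc(OCc5ccccc5)c(OCc5ccccc5)c3)[C@H](OCc5ccccc5)[C@H]4O[Si](C)(C)C(C)(C)C)[C@H]1OCc5ccccc5 | intermediate
28 | (3R,4S)-3,7-bis(benzyloxy)-8-iodo-4-ArL-chroman-2-ol (both C2 anomers) | OC1Oc3c(ccc(OCc5ccccc5)c3I)[C@H](c3cc4c(c(OCc5ccccc5)c3OCc5ccccc5)O[C@H](c3ccc(OCc5ccccc5)c(OCc5ccccc5)c3)[C@H](OCc5ccccc5)[C@H]4O[Si](C)(C)C(C)(C)C)[C@H]1OCc5ccccc5 | intermediate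
29 | 1-(benzyloxy)-4-bromobenzene | Brc1ccc(OCc2ccccc2)cc1 | starting material
30 | 4-(benzyloxy)phenylmagnesium bromide | Br[Mg]c1ccc(OCc2ccccc2)cc1 | intermediate
31 | bromomagnesium phenoxide of the ring-opened (2R)-2-(benzyloxy)-3-aryl-3-ArL-propanal | Br[Mg]Oc3c(ccc(OCc5ccccc5)c3I)[C@H](c3cc4c(c(OCc5ccccc5)c3OCc5ccccc5)O[C@H](c3ccc(OCc5ccccc5)c(OCc5ccccc5)c3)[C@H](OCc5ccccc5)[C@H]4O[Si](C)(C)C(C)(C)C)[C@@H](OCc5ccccc5)C=O | intermediate
32 | (1R,2R)-2-(benzyloxy)-3-[4-(benzyloxy)-2-hydroxy-3-iodophenyl]-1-[4-(benzyloxy)phenyl]-3-ArL-propan-1-ol | Oc3c(ccc(OCc5ccccc5)c3I)[C@H](c3cc4c(c(OCc5ccccc5)c3OCc5ccccc5)O[C@H](c3ccc(OCc5ccccc5)c(OCc5ccccc5)c3)[C@H](OCc5ccccc5)[C@H]4O[Si](C)(C)C(C)(C)C)[C@@H](OCc5ccccc5)[C@H](O)c1ccc(OCc5ccccc5)cc1 | intermediate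
33 | 4-chlorobenzenesulfonate of the phenol of 32 (key-step precursor) | Clc6ccc(cc6)S(=O)(=O)Oc3c(ccc(OCc5ccccc5)c3I)[C@H](c3cc4c(c(OCc5ccccc5)c3OCc5ccccc5)O[C@H](c3ccc(OCc5ccccc5)c(OCc5ccccc5)c3)[C@H](OCc5ccccc5)[C@H]4O[Si](C)(C)C(C)(C)C)[C@@H](OCc5ccccc5)[C@H](O)c1ccc(OCc5ccccc5)cc1 | intermediate
34 | C2 chloromagnesium alkoxide, C8 arylmagnesium chloride of 33 | Clc6ccc(cc6)S(=O)(=O)Oc3c(ccc(OCc5ccccc5)c3[Mg]Cl)[C@H](c3cc4c(c(OCc5ccccc5)c3OCc5ccccc5)O[C@H](c3ccc(OCc5ccccc5)c(OCc5ccccc5)c3)[C@H](OCc5ccccc5)[C@H]4O[Si](C)(C)C(C)(C)C)[C@@H](OCc5ccccc5)[C@H](O[Mg]Cl)c1ccc(OCc5ccccc5)cc1 | intermediate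
35 | C8–C8a aryne bearing the C2 chloromagnesium alkoxide | C1#CC(OCc5ccccc5)=CC=C1[C@H](c3cc4c(c(OCc5ccccc5)c3OCc5ccccc5)O[C@H](c3ccc(OCc5ccccc5)c(OCc5ccccc5)c3)[C@H](OCc5ccccc5)[C@H]4O[Si](C)(C)C(C)(C)C)[C@@H](OCc5ccccc5)[C@H](O[Mg]Cl)c1ccc(OCc5ccccc5)cc1 | intermediate
36 | cyclised flavan with chloromagnesium on C8 | c5ccccc5COc1ccc([C@H]2Oc3c(ccc(OCc5ccccc5)c3[Mg]Cl)[C@H](c3cc4c(c(OCc5ccccc5)c3OCc5ccccc5)O[C@H](c3ccc(OCc5ccccc5)c(OCc5ccccc5)c3)[C@H](OCc5ccccc5)[C@H]4O[Si](C)(C)C(C)(C)C)[C@H]2OCc5ccccc5)cc1 | intermediate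
37 | cyclised flavan C8 dimethyl boronate | c5ccccc5COc1ccc([C@H]2Oc3c(ccc(OCc5ccccc5)c3B(OC)OC)[C@H](c3cc4c(c(OCc5ccccc5)c3OCc5ccccc5)O[C@H](c3ccc(OCc5ccccc5)c(OCc5ccccc5)c3)[C@H](OCc5ccccc5)[C@H]4O[Si](C)(C)C(C)(C)C)[C@H]2OCc5ccccc5)cc1 | intermediate
38 | (2R,3R)-3,7-bis(benzyloxy)-2-[4-(benzyloxy)phenyl]-4β-ArL-chroman-8-ol (key-step product) | c5ccccc5COc1ccc([C@H]2Oc3c(ccc(OCc5ccccc5)c3O)[C@H](c3cc4c(c(OCc5ccccc5)c3OCc5ccccc5)O[C@H](c3ccc(OCc5ccccc5)c(OCc5ccccc5)c3)[C@H](OCc5ccccc5)[C@H]4O[Si](C)(C)C(C)(C)C)[C@H]2OCc5ccccc5)cc1 | intermediate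
39 | desilylated octabenzyl ether (free C8–OH and 4β C4'–OH) | c5ccccc5COc1ccc([C@H]2Oc3c(ccc(OCc5ccccc5)c3O)[C@H](c3cc4c(c(OCc5ccccc5)c3OCc5ccccc5)O[C@H](c3ccc(OCc5ccccc5)c(OCc5ccccc5)c3)[C@H](OCc5ccccc5)[C@H]4O)[C@H]2OCc5ccccc5)cc1 | intermediate
40 | CNP0275688.1, (2R,3R,4S)-2-(4-hydroxyphenyl)-4-[(2R,3R,4S)-2-(3,4-dihydroxyphenyl)-3,4,7,8-tetrahydroxychroman-6-yl]chroman-3,7,8-triol | Oc1ccc([C@H]2Oc3c(ccc(O)c3O)[C@H](c3cc4c(c(O)c3O)O[C@H](c3ccc(O)c(O)c3)[C@H](O)[C@H]4O)[C@H]2O)cc1 | target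

**Step count**
Total: 24 steps.
Longest linear sequence: 20 steps (1–3, 5–8, 10–13, 16–24).

**Steps most likely to fail**

Step 22. The magnesium alkoxide may add too slowly. The aryne would then be intercepted by residual iPrMgCl or by the C3 ether oxygen, or the C8 arylmagnesium could be protonated before borylation.
The fallback uses known chemistry only and takes the original C8a oxygen as O1. It sets out from 32. MnO2 in CH2Cl2 oxidises the benzylic C2 alcohol to the aryl ketone F1. Zn(BH4)2 in Et2O reduces F1 under chelation control to the 2,3-anti alcohol F2. An intramolecular Mitsunobu etherification (PPh3, diisopropyl azodicarboxylate, THF) lets the C8a phenol displace the activated C2 oxygen with inversion and gives the 2,3-cis 8-iodoflavan F3. Iodine–magnesium exchange on F3 with iPrMgCl, then B(OMe)3 and alkaline H2O2, comes back to the route at 38.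

Step 16. Transmetalation and insertion of the bulky ortho-alkoxy boronic acid may be slow enough for protodeboronation to win. Insertion of rhodium into the C8–I bond could also erode the acceptor.
The fallback replaces catalyst control by a stoichiometric organocopper addition with separation of diastereomers. It sets out from bromide 18. Bromine–lithium exchange gives 19, and CuBr·SMe2 converts it into the arylcopper F4. BF3·OEt2 then promotes conjugate addition of F4 to 23 at −78 °C. Because ArL is a single enantiomer, the product and its 4α epimer F5 are diastereomers and are separated by chromatography. The route is rejoined at 24.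

Step 24. As the phenols are unveiled, the benzylic C4'–OH (para to the C7' oxygen) may be lost by hydrogenolysis, or debenzylation may stall.
The fallback inverts the order of the two deprotections so that the bulky silyl ether shields C4'–O during hydrogenation. It sets out from 38. H2 over Pd(OH)2/C gives the free polyphenol that still carries the C4' silyl ether, F6. Et3N·3HF in MeCN then removes the silyl group and arrives at 40.

**Further compounds**
F1 | step 22 | (2R)-2-(benzyloxy)-3-[4-(benzyloxy)-2-hydroxy-3-iodophenyl]-1-[4-(benzyloxy)phenyl]-3-ArL-propan-1-one | Oc3c(ccc(OCc5ccccc5)c3I)[C@H](c3cc4c(c(OCc5ccccc5)c3OCc5ccccc5)O[C@H](c3ccc(OCc5ccccc5)c(OCc5ccccc5)c3)[C@H](OCc5ccccc5)[C@H]4O[Si](C)(C)C(C)(C)C)[C@@H](OCc5ccccc5)C(=O)c1ccc(OCc5ccccc5)cc1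
F2 | step 22 | C2 epimer of 32 (flavan C2–OH and C3–OBn anti) | Oc3c(ccc(OCc5ccccc5)c3I)[C@H](c3cc4c(c(OCc5ccccc5)c3OCc5ccccc5)O[C@H](c3ccc(OCc5ccccc5)c(OCc5ccccc5)c3)[C@H](OCc5ccccc5)[C@H]4O[Si](C)(C)C(C)(C)C)[C@@H](OCc5ccccc5)[C@@H](O)c1ccc(OCc5ccccc5)cc1
F3 | step 22 | (2R,3R)-3,7-bis(benzyloxy)-2-[4-(benzyloxy)phenyl]-8-iodo-4β-ArL-chroman | c5ccccc5COc1ccc([C@H]2Oc3c(ccc(OCc5ccccc5)c3I)[C@H](c3cc4c(c(OCc5ccccc5)c3OCc5ccccc5)O[C@H](c3ccc(OCc5ccccc5)c(OCc5ccccc5)c3)[C@H](OCc5ccccc5)[C@H]4O[Si](C)(C)C(C)(C)C)[C@H]2OCc5ccccc5)cc1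
F4 | step 16 | ArL-copper (6-cuprio derivative of 17) | [Cu]c1cc2c(c(OCc5ccccc5)c1OCc5ccccc5)O[C@H](c3ccc(OCc5ccccc5)c(OCc5ccccc5)c3)[C@H](OCc5ccccc5)[C@H]2O[Si](C)(C)C(C)(C)C
F5 | step 16 | C4 epimer of 24 (ArL on the α face) | O=C1Oc3c(ccc(OCc5ccccc5)c3I)[C@@H](c3cc4c(c(OCc5ccccc5)c3OCc5ccccc5)O[C@H](c3ccc(OCc5ccccc5)c(OCc5ccccc5)c3)[C@H](OCc5ccccc5)[C@H]4O[Si](C)(C)C(C)(C)C)C1
F6 | step 24 | C4'-O-(tert-butyldimethylsilyl) ether of 40 | Oc1ccc([C@H]2Oc3c(ccc(O)c3O)[C@H](c3cc4c(c(O)c3O)O[C@H](c3ccc(O)c(O)c3)[C@H](O)[C@H]4O[Si](C)(C)C(C)(C)C)[C@H]2O)cc1
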